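**Strategy.** The 1,2-dioxane is disconnected at its O1–C6 bond. C6, the fully substituted ring carbon, lies γ to the side-chain ketone (C6–C7–C8–C9=O), the retron of a homo-conjugate addition. The precursor therefore carries C6, C7 and C8 as a cyclopropane conjugated to the complete α-methylene ketone, and a (3S)-hydroperoxide on the propanoate arm. One Lewis-acid step opens the three-membered carbocycle at C6 with inversion, closes the peroxide ring, unveils the C7–C8 ethano bridge and sets the quaternary stereocentre, giving the target directly. The cyclopropane comes from geraniol by Charette cyclopropanation; an Evans aldol and a triflate perhydrolysis supply the hydroperoxide.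

Key step: step 12

Remark on the chemistry: locants in the text are those of the target (dioxane O1, O2, C3–C6; chain on C6: C7, C8, C9 = ketone carbon, C10 = methylidene-bearing carbon). The carbinol centre made in step 6 is carried as both epimers, because step 10 oxidises it.

Step 1
Reactants: 1 6-methylhept-5-en-2-one
Product: 2 6-hydroxy-6-methylheptan-2-one
Conditions: 35% aq. H2SO4, 0 °C → rt
Reagents that add atoms: water, O
Why: Markovnikov acid-catalysed hydration of the trisubstituted alkene through the tertiary carbocation should give the tertiary alcohol, the ketone being inert.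

Step 2
Reactants: 2 6-hydroxy-6-methylheptan-2-one
Product: 3 6-methyl-6-(trimethylsilyloxy)heptan-2-one
Conditions: TMSCl, imidazole, DMF, rt
Reagents that add atoms: chlorotrimethylsilane, C[Si](C)(C)Cl
Why: Silyl ether formation masks the tertiary hydroxyl for the organolithium chemistry of step 6, and the trimethylsilyl group is chosen because step 9 removes it without an extra operation.

Step 3
Reactants: 3 6-methyl-6-(trimethylsilyloxy)heptan-2-one
Product: 4 N'-[6-methyl-6-(trimethylsilyloxy)heptan-2-ylidene]-2,4,6-tri(propan-2-yl)benzenesulfonohydrazide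
Conditions: 2,4,6-tri(propan-2-yl)benzenesulfonohydrazide, THF, rt (no acid)
Reagents that add atoms: 2,4,6-tri(propan-2-yl)benzenesulfonohydrazide, NNS(=O)(=O)c1c(C(C)C)cc(C(C)C)cc1C(C)C
Why: Hydrazone formation (condensation of the methyl ketone with the arylsulfonylhydrazide) gives the Shapiro precursor, and the neutral medium spares the silyl ether.

Step 4
Reactants: 5 geraniol
Product: 6 [(1S,2S)-2-methyl-2-(4-methylpent-3-en-1-yl)cyclopropyl]methanol
Conditions: Et2Zn, CH2I2, DME, (4R,5R)-2-butyl-N,N,N',N'-tetramethyl-1,3,2-dioxaborolane-4,5-dicarboxamide (1.2 equiv), CH2Cl2, −10 °C → rt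
Reagents that add atoms: diiodomethane, ICI
Why: Charette asymmetric Simmons–Smith cyclopropanation, in which the zinc alkoxide of the allylic alcohol is held by the chiral dioxaborolane so that CH2 is transferred stereospecifically (syn) to one face of the (E)-alkene, setting both ring centres (1S,2S), the quaternary one being the future C6, while the remote alkene lacks the directing hydroxyl and should not react.

Step 5
Reactants: 6 [(1S,2S)-2-methyl-2-(4-methylpent-3-en-1-yl)cyclopropyl]methanol
Product: 7 (1S,2S)-2-methyl-2-(4-methylpent-3-en-1-yl)cyclopropane-1-carbaldehyde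
Conditions: TEMPO (cat.), PhI(OAc)2, CH2Cl2, rt
Reagents that add atoms: none
Why: Oxoammonium (TEMPO) oxidation should stop at the aldehyde and leave the alkene and the cyclopropane untouched.

Step 6
Reactants: 4 N'-[6-methyl-6-(trimethylsilyloxy)heptan-2-ylidene]-2,4,6-tri(propan-2-yl)benzenesulfonohydrazide; 7 (1S,2S)-2-methyl-2-(4-methylpent-3-en-1-yl)cyclopropane-1-carbaldehyde
Product: 10 6-methyl-2-methylidene-1-[(1S,2S)-2-methyl-2-(4-methylpent-3-en-1-yl)cyclopropyl]-6-(trimethylsilyloxy)heptyl acetate (both epimers at the acetoxy-bearing carbon), via vinyllithium 8 (not isolated), via lithium alkoxide 9 (not isolated)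
Conditions: 4, n-BuLi (2.1 equiv), TMEDA–hexane, −78 → 0 °C; then 7, −78 °C; then Ac2O, −78 °C → rt
Reagents that add atoms: acetic anhydride, CC(=O)OC(C)=O
Why: Shapiro reaction (metalation on the methyl side, loss of sulfinate and N2) gives the 2-lithio-1-alkene, which adds 1,2 to the aldehyde, and acetylation of the alkoxide in the same flask deactivates the new 1,1-disubstituted alkene for step 7; the carbinol centre forms without control and is removed in step 10.

Step 7
Reactants: 10 6-methyl-2-methylidene-1-[(1S,2S)-2-methyl-2-(4-methylpent-3-en-1-yl)cyclopropyl]-6-(trimethylsilyloxy)heptyl acetate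
Product: 11 6-methyl-2-methylidene-1-[(1S,2S)-2-methyl-2-(3-oxopropyl)cyclopropyl]-6-(trimethylsilyloxy)heptyl acetate
Conditions: O3 (1 equiv, Sudan red 7B as indicator), CH2Cl2, −78 °C; then PPh3
Reagents that add atoms: ozone, [O-][O+]=O
Why: Chemoselective ozonolysis, since ozone should attack the electron-rich trisubstituted alkene much faster than the 1,1-disubstituted alkene that bears the electron-withdrawing allylic acetate, and reductive work-up gives the aldehyde that becomes C3.

Step 8
Reactants: 11 6-methyl-2-methylidene-1-[(1S,2S)-2-methyl-2-(3-oxopropyl)cyclopropyl]-6-(trimethylsilyloxy)heptyl acetate; 12 (4S)-4-benzyl-3-propanoyl-1,3-oxazolidin-2-one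
Product: 14 (4S)-4-benzyl-3-[(2S,3R)-5-{(1S,2S)-2-[1-acetoxy-6-methyl-2-methylidene-6-(trimethylsilyloxy)heptyl]-1-methylcyclopropyl}-3-hydroxy-2-methylpentanoyl]-1,3-oxazolidin-2-one, via boron enolate 13 (not isolated)
Conditions: 12, Bu2BOTf, i-Pr2NEt, CH2Cl2, −78 → 0 °C; then 11, −78 → 0 °C; pH 7 buffer, MeOH, 30% H2O2
Reagents that add atoms: none
Why: Evans syn aldol reaction, in which the (Z)-dibutylboron enolate reacts through a closed Zimmerman–Traxler transition state on the face away from the benzyl group and so sets (2S,3R) under auxiliary control.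

Step 9
Reactants: 14 (4S)-4-benzyl-3-[(2S,3R)-5-{(1S,2S)-2-[1-acetoxy-6-methyl-2-methylidene-6-(trimethylsilyloxy)heptyl]-1-methylcyclopropyl}-3-hydroxy-2-methylpentanoyl]-1,3-oxazolidin-2-one
Product: 15 methyl (2S,3R)-5-[(1S,2S)-2-(1,6-dihydroxy-6-methyl-2-methylideneheptyl)-1-methylcyclopropyl]-3-hydroxy-2-methylpentanoate (both epimers at the allylic carbinol carbon)
Conditions: NaOMe (cat.), MeOH, 0 °C; then aq. citric acid, MeOH, rt
Reagents that add atoms: methanol, CO
Why: Methoxide-mediated transesterification cleaves the imide to the methyl ester and the acetate to the alcohol, and the mildly acidic work-up completes loss of the tertiary trimethylsilyl ether, no stereocentre being touched.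

Step 10
Reactants: 15 methyl (2S,3R)-5-[(1S,2S)-2-(1,6-dihydroxy-6-methyl-2-methylideneheptyl)-1-methylcyclopropyl]-3-hydroxy-2-methylpentanoate
Product: 16 methyl (2S,3R)-3-hydroxy-5-[(1S,2S)-2-(6-hydroxy-6-methyl-2-methylideneheptanoyl)-1-methylcyclopropyl]-2-methylpentanoate
Conditions: MnO2 (activated, excess), CH2Cl2, rt
Reagents that add atoms: none
Why: Chemoselective allylic oxidation, since MnO2 should oxidise only the allylic, cyclopropyl-activated carbinol and leave the saturated C3 alcohol and the tertiary alcohol alone, which also removes the uncontrolled carbinol centre.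

Step 11
Reactants: 16 methyl (2S,3R)-3-hydroxy-5-[(1S,2S)-2-(6-hydroxy-6-methyl-2-methylideneheptanoyl)-1-methylcyclopropyl]-2-methylpentanoate
Product: 18 methyl (2S,3S)-3-hydroperoxy-5-[(1S,2S)-2-(6-hydroxy-6-methyl-2-methylideneheptanoyl)-1-methylcyclopropyl]-2-methylpentanoate, via triflate 17 (not isolated)
Conditions: Tf2O (1.05 equiv), 2,6-lutidine, CH2Cl2, −78 °C; then anhydrous H2O2 in Et2O (excess), −78 → 0 °C
Reagents that add atoms: hydrogen peroxide, OO
Why: Triflation of the secondary alcohol (the tertiary one is too hindered at −78 °C) followed by SN2 perhydrolysis of the secondary triflate with neutral hydrogen peroxide should invert C3 from R to S, and the absence of strong base is meant to suppress elimination and epoxidation of the enone.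

Step 12
Reactants: 18 methyl (2S,3S)-3-hydroperoxy-5-[(1S,2S)-2-(6-hydroxy-6-methyl-2-methylideneheptanoyl)-1-methylcyclopropyl]-2-methylpentanoate
Product: 19 aikupikoxide D, methyl (2S)-2-[(3S,6R)-6-(8-hydroxy-8-methyl-4-methylidene-3-oxononyl)-6-methyl-1,2-dioxan-3-yl]propanoate
Conditions: Sc(OTf)3 (10 mol %), 4 Å MS, CH2Cl2 (0.005 M), −20 °C → rt
Reagents that add atoms: none
Why: Proposed new method: Sc(OTf)3 binds the C9 carbonyl and polarises the C6–C8 bond of the cyclopropane, so that the tethered hydroperoxide oxygen attacks the fully substituted C6 from the side opposite to the departing C8 in a borderline SN2 homo-conjugate (1,5-) addition, and the scandium dienolate so formed is protonated at C8 by the proton released from the hydroperoxide (net isomerisation with catalyst turnover). The closest known reaction types are the Lewis-acid-catalysed ring opening of donor–acceptor cyclopropane-1,1-diesters by hydroperoxides, the acid-promoted opening of 2,2-dialkylcyclopropyl ketones at the tertiary carbon by O–H and halide nucleophiles, and the intramolecular opening of 2,2-disubstituted oxetanes by hydroperoxides with inversion. The 1,2-dioxane closes in the 6-exo-tet mode, the breaking C6–C8 bond being exocyclic to the forming ring. The new quaternary stereocentre C6 is controlled by the (S) configuration of the cyclopropane carbon set in step 4, which is inverted to (6R), while C3 and the α-methyl centre are spectators. The step needs attack at C6 (not at C7, the ester carbonyl or the enone) and capture before a free tertiary cation forms; the tertiary ring carbon as the best cation-stabilising site, the six-membered transition state, and a redox-inert trivalent scandium catalyst in a non-ionising solvent at low temperature and high dilution are meant to secure this.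

**Compound list**

1 | 6-methylhept-5-en-2-one | CC(=O)CCC=C(C)C | starting material
2 | 6-hydroxy-6-methylheptan-2-one | CC(=O)CCCC(C)(C)O | intermediate
3 | 6-methyl-6-(trimethylsilyloxy)heptan-2-one | CC(=O)CCCC(C)(C)O[Si](C)(C)C | intermediate
4 | N'-[6-methyl-6-(trimethylsilyloxy)heptan-2-ylidene]-2,4,6-tri(propan-2-yl)benzenesulfonohydrazide | CC(CCCC(C)(C)O[Si](C)(C)C)=NNS(=O)(=O)c1c(C(C)C)cc(C(C)C)cc1C(C)C | intermediate
5 | geraniol, (2E)-3,7-dimethylocta-2,6-dien-1-ol | CC(C)=CCC/C(C)=C/CO | starting material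
6 | [(1S,2S)-2-methyl-2-(4-methylpent-3-en-1-yl)cyclopropyl]methanol | OC[C@H]1C[C@]1(C)CCC=C(C)C | intermediate
7 | (1S,2S)-2-methyl-2-(4-methylpent-3-en-1-yl)cyclopropane-1-carbaldehyde | O=C[C@H]1C[C@]1(C)CCC=C(C)C | intermediate
8 | [6-methyl-6-(trimethylsilyloxy)hept-1-en-2-yl]lithium (not isolated) | [Li]C(=C)CCCC(C)(C)O[Si](C)(C)C | intermediate
9 | lithium 6-methyl-2-methylidene-1-[(1S,2S)-2-methyl-2-(4-methylpent-3-en-1-yl)cyclopropyl]-6-(trimethylsilyloxy)heptan-1-olate, both epimers at the carbinol carbon (not isolated) | [Li]OC(C(=C)CCCC(C)(C)O[Si](C)(C)C)[C@H]1C[C@]1(C)CCC=C(C)C | intermediate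
10 | 6-methyl-2-methylidene-1-[(1S,2S)-2-methyl-2-(4-methylpent-3-en-1-yl)cyclopropyl]-6-(trimethylsilyloxy)heptyl acetate, both epimers at the acetoxy-bearing carbon | C=C(CCCC(C)(C)O[Si](C)(C)C)C(OC(C)=O)[C@H]1C[C@]1(C)CCC=C(C)C | intermediate
11 | 6-methyl-2-methylidene-1-[(1S,2S)-2-methyl-2-(3-oxopropyl)cyclopropyl]-6-(trimethylsilyloxy)heptyl acetate, both epimers at the acetoxy-bearing carbon | C=C(CCCC(C)(C)O[Si](C)(C)C)C(OC(C)=O)[C@H]1C[C@]1(C)CCC=O | intermediate
12 | (4S)-4-benzyl-3-propanoyl-1,3-oxazolidin-2-one | CCC(=O)N1C(=O)OC[C@@H]1Cc1ccccc1 | starting material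
13 | (4S)-4-benzyl-3-[(1Z)-1-(dibutylboranyloxy)prop-1-en-1-yl]-1,3-oxazolidin-2-one (not isolated) | C/C=C(\OB(CCCC)CCCC)N1C(=O)OC[C@@H]1Cc1ccccc1 | intermediate
14 | (4S)-4-benzyl-3-[(2S,3R)-5-{(1S,2S)-2-[1-acetoxy-6-methyl-2-methylidene-6-(trimethylsilyloxy)heptyl]-1-methylcyclopropyl}-3-hydroxy-2-methylpentanoyl]-1,3-oxazolidin-2-one, both epimers at the acetoxy-bearing carbon | C=C(CCCC(C)(C)O[Si](C)(C)C)C(OC(C)=O)[C@H]1C[C@]1(C)CC[C@@H](O)[C@H](C)C(=O)N2C(=O)OC[C@@H]2Cc3ccccc3 | intermediate
15 | methyl (2S,3R)-5-[(1S,2S)-2-(1,6-dihydroxy-6-methyl-2-methylideneheptyl)-1-methylcyclopropyl]-3-hydroxy-2-methylpentanoate, both epimers at the allylic carbinol carbon | C=C(CCCC(C)(C)O)C(O)[C@H]1C[C@]1(C)CC[C@@H](O)[C@H](C)C(=O)OC | intermediate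
16 | methyl (2S,3R)-3-hydroxy-5-[(1S,2S)-2-(6-hydroxy-6-methyl-2-methylideneheptanoyl)-1-methylcyclopropyl]-2-methylpentanoate | C=C(CCCC(C)(C)O)C(=O)[C@H]1C[C@]1(C)CC[C@@H](O)[C@H](C)C(=O)OC | intermediate
17 | methyl (2S,3R)-5-[(1S,2S)-2-(6-hydroxy-6-methyl-2-methylideneheptanoyl)-1-methylcyclopropyl]-2-methyl-3-(trifluoromethanesulfonyloxy)pentanoate (not isolated) | C=C(CCCC(C)(C)O)C(=O)[C@H]1C[C@]1(C)CC[C@@H](OS(=O)(=O)C(F)(F)F)[C@H](C)C(=O)OC | intermediate
18 | methyl (2S,3S)-3-hydroperoxy-5-[(1S,2S)-2-(6-hydroxy-6-methyl-2-methylideneheptanoyl)-1-methylcyclopropyl]-2-methylpentanoate | C=C(CCCC(C)(C)O)C(=O)[C@H]1C[C@]1(C)CC[C@H](OO)[C@H](C)C(=O)OC | intermediate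
19 | aikupikoxide D, methyl (2S)-2-[(3S,6R)-6-(8-hydroxy-8-methyl-4-methylidene-3-oxononyl)-6-methyl-1,2-dioxan-3-yl]propanoate | C=C(CCCC(C)(C)O)C(=O)CC[C@@]1(C)CC[C@@H]([C@H](C)C(=O)OC)OO1 | target

**Step count.** Total: 12 steps. Longest linear sequence: 10 steps (steps 1–3, then 6–12; the geraniol branch, steps 4–12, is 9).

**Steps most likely to fail**

Step 12 (labelled key step). The process at risk is ionisation of the scandium-bound cyclopropyl ketone to a free tertiary cation before the peroxide oxygen has bonded. That would erode the configuration at C6 and allow capture by the carbonyl oxygen (ring expansion to a dihydrofuran) or elimination; acid-induced heterolysis of the O–O bond is a further loss channel. The fallback uses known reactions only, but gives up control at C6. It sets out from enone 16, whose acyl group is cis to the ring methyl. Heating 16 in degassed toluene (about 170 °C, sealed vessel, BHT) should bring about the thermal homo-1,5-hydrogen shift (retro-ene opening of a cis-alkyl cyclopropyl ketone) to methyl (2S,3R)-3,14-dihydroxy-2,14-dimethyl-6,10-dimethylidene-9-oxopentadecanoate F1. Triflation and perhydrolysis as in step 11 should give, through the triflate F2, the alkenyl hydroperoxide F3. Cycloperoxymercuration with Hg(OAc)2 (cat. HClO4, CH2Cl2; 6-exo, Markovnikov) should give the organomercurial F4. Reduction of its C–Hg bond with Bu3SnH should then give 19 together with its C6 epimer F5, to be separated by chromatography. The fallback comes back to the route at 19.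

Step 11. The process at risk is 1,2-elimination of the β-triflyloxy ester to the conjugated ester (the α-hydrogen is acidic) outrunning substitution at the hindered secondary carbon. The fallback keeps the ester carbonyl out of the molecule until the peroxide ring is closed. It sets out from aldehyde 11. Roush crotylboration with the (Z)-crotylboronate of (R,R)-diisopropyl tartrate (toluene, 4 Å MS, −78 °C) should give the syn homoallylic alcohol F6. K2CO3 in MeOH then removes acetate and silyl group to give the triol F7, and MnO2 gives the enone F8. Tf2O and then H2O2, as in step 11 but now without an acidic α-hydrogen, should give the hydroperoxide F10 through the triflate F9. The Sc(OTf)3 ring closure of step 12 gives the vinyl-substituted dioxane F11. Ozonolysis of the monosubstituted alkene (the electron-poor enone alkene should react much more slowly; PPh3 work-up) gives the aldehyde F12, Pinnick oxidation gives the acid F13, and MeI with KHCO3 in DMF returns to the route at 19.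

Step 6. The process at risk is incomplete or misdirected metalation of the hydrazone, and quenching of the vinyllithium by proton transfer before it adds to the hindered aldehyde. The fallback replaces the organolithium by a Nozaki–Hiyama–Kishi coupling. It sets out from ketone 3: LDA (THF, −78 °C) and PhNTf2 should give the terminal enol triflate F14. CrCl2 with catalytic NiCl2 in DMF should couple F14 with aldehyde 7 to give the allylic alcohol F15, and Ac2O, pyridine and DMAP return to the route at acetate 10.

Further compounds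
F1 | step 12 | methyl (2S,3R)-3,14-dihydroxy-2,14-dimethyl-6,10-dimethylidene-9-oxopentadecanoate | C=C(CCCC(C)(C)O)C(=O)CCC(=C)CC[C@@H](O)[C@H](C)C(=O)OC
F2 | step 12 | methyl (2S,3R)-14-hydroxy-2,14-dimethyl-6,10-dimethylidene-9-oxo-3-(trifluoromethanesulfonyloxy)pentadecanoate | C=C(CCCC(C)(C)O)C(=O)CCC(=C)CC[C@@H](OS(=O)(=O)C(F)(F)F)[C@H](C)C(=O)OC
F3 | step 12 | methyl (2S,3S)-3-hydroperoxy-14-hydroxy-2,14-dimethyl-6,10-dimethylidene-9-oxopentadecanoate | C=C(CCCC(C)(C)O)C(=O)CCC(=C)CC[C@H](OO)[C@H](C)C(=O)OC
F4 | step 12 | methyl (2S)-2-[(3S)-6-(acetoxymercuriomethyl)-6-(8-hydroxy-8-methyl-4-methylidene-3-oxononyl)-1,2-dioxan-3-yl]propanoate, both C6 epimers | C=C(CCCC(C)(C)O)C(=O)CCC1(C[Hg]OC(C)=O)CC[C@@H]([C@H](C)C(=O)OC)OO1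
F5 | step 12 | methyl (2S)-2-[(3S,6S)-6-(8-hydroxy-8-methyl-4-methylidene-3-oxononyl)-6-methyl-1,2-dioxan-3-yl]propanoate | C=C(CCCC(C)(C)O)C(=O)CC[C@]1(C)CC[C@@H]([C@H](C)C(=O)OC)OO1
F6 | step 11 | 1-{(1S,2S)-2-[(3R,4R)-3-hydroxy-4-methylhex-5-en-1-yl]-2-methylcyclopropyl}-6-methyl-2-methylidene-6-(trimethylsilyloxy)heptyl acetate, both epimers at the acetoxy-bearing carbon | C=C(CCCC(C)(C)O[Si](C)(C)C)C(OC(C)=O)[C@H]1C[C@]1(C)CC[C@@H](O)[C@H](C)C=C
F7 | step 11 | 1-{(1S,2S)-2-[(3R,4R)-3-hydroxy-4-methylhex-5-en-1-yl]-2-methylcyclopropyl}-6-methyl-2-methylideneheptane-1,6-diol, both epimers at C1 | C=C(CCCC(C)(C)O)C(O)[C@H]1C[C@]1(C)CC[C@@H](O)[C@H](C)C=C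
F8 | step 11 | 6-hydroxy-1-{(1S,2S)-2-[(3R,4R)-3-hydroxy-4-methylhex-5-en-1-yl]-2-methylcyclopropyl}-6-methyl-2-methylideneheptan-1-one | C=C(CCCC(C)(C)O)C(=O)[C@H]1C[C@]1(C)CC[C@@H](O)[C@H](C)C=C
F9 | step 11 | (3R,4R)-1-[(1S,2S)-2-(6-hydroxy-6-methyl-2-methylideneheptanoyl)-1-methylcyclopropyl]-4-methylhex-5-en-3-yl trifluoromethanesulfonate | C=C(CCCC(C)(C)O)C(=O)[C@H]1C[C@]1(C)CC[C@@H](OS(=O)(=O)C(F)(F)F)[C@H](C)C=C
F10 | step 11 | 1-{(1S,2S)-2-[(3S,4R)-3-hydroperoxy-4-methylhex-5-en-1-yl]-2-methylcyclopropyl}-6-hydroxy-6-methyl-2-methylideneheptan-1-one | C=C(CCCC(C)(C)O)C(=O)[C@H]1C[C@]1(C)CC[C@H](OO)[C@H](C)C=C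
F11 | step 11 | 1-{(3S,6R)-3-[(2R)-but-3-en-2-yl]-6-methyl-1,2-dioxan-6-yl}-8-hydroxy-8-methyl-4-methylidenenonan-3-one | C=C(CCCC(C)(C)O)C(=O)CC[C@@]1(C)CC[C@@H]([C@H](C)C=C)OO1
F12 | step 11 | (2S)-2-[(3S,6R)-6-(8-hydroxy-8-methyl-4-methylidene-3-oxononyl)-6-methyl-1,2-dioxan-3-yl]propanal | C=C(CCCC(C)(C)O)C(=O)CC[C@@]1(C)CC[C@@H]([C@H](C)C=O)OO1
F13 | step 11 | (2S)-2-[(3S,6R)-6-(8-hydroxy-8-methyl-4-methylidene-3-oxononyl)-6-methyl-1,2-dioxan-3-yl]propanoic acid | C=C(CCCC(C)(C)O)C(=O)CC[C@@]1(C)CC[C@@H]([C@H](C)C(=O)O)OO1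
F14 | step 6 | 6-methyl-6-(trimethylsilyloxy)hept-1-en-2-yl trifluoromethanesulfonate | C=C(CCCC(C)(C)O[Si](C)(C)C)OS(=O)(=O)C(F)(F)F
F15 | step 6 | 6-methyl-2-methylidene-1-[(1S,2S)-2-methyl-2-(4-methylpent-3-en-1-yl)cyclopropyl]-6-(trimethylsilyloxy)heptan-1-ol, both epimers at C1 | C=C(CCCC(C)(C)O[Si](C)(C)C)C(O)[C@H]1C[C@]1(C)CCC=C(C)C
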